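Ring A of the isoflavone is disconnected at C8–C8a and C4a–C5. C5, C6, C7 and C8, with the C6 and C7 methoxy groups, come from 3,4-dimethoxyfuran, whose ring oxygen ends on C8; C4a and C8a come from an alkoxy ynone that already carries C4, C3 and ring B. Cycloaddition followed by acid opening of the oxygen bridge builds the fully oxygenated ring A in one operation and leaves the C8 and C8a oxygens differentiated. The precursor is 4-ethoxy-1-(3,4,5-trimethoxyphenyl)but-3-yn-2-one; ethyl is preferred to benzyl because benzyl alkynyl ethers rearrange sigmatropically on mild heating.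

Key step: step 3

Remark: the O-alkyl group of the ynol ether is treated as a protecting group. Ethoxyacetylene (sold as a hexane solution) and 3,4-dimethoxyfuran are taken as purchasable. Adduct 9 is racemic and its stereocentres vanish within the same step.

Step 1
Reactants: 1 3,4,5-trimethoxyphenylacetic acid
Product: 3 N-methoxy-N-methyl-2-(3,4,5-trimethoxyphenyl)acetamide, via acyl imidazolide 2 (not isolated)
Conditions: CDI, CH2Cl2, rt; then MeNHOMe·HCl, rt
Reagents that add atoms: N,O-dimethylhydroxylamine hydrochloride, CNOC.Cl
Why: Activation of the acid as its acyl imidazolide and aminolysis is the standard Weinreb amide synthesis, and the imidazole set free takes up the HCl of the amine salt.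

Step 2
Reactants: 3 N-methoxy-N-methyl-2-(3,4,5-trimethoxyphenyl)acetamide; 4 ethoxyacetylene
Product: 7 4-ethoxy-1-(3,4,5-trimethoxyphenyl)but-3-yn-2-one, via lithium ethoxyacetylide 5 (not isolated), via lithium hemiaminal adduct 6 (not isolated)
Conditions: 4, n-BuLi, THF, −78 °C; then 3, −78 to −20 °C; recool, AcOH (THF), −78 °C, then pH 7 buffer
Reagents that add atoms: none
Why: This is a Weinreb ketone synthesis with a lithium acetylide, in which the N,O-chelated tetrahedral adduct 6 persists until the cold quench, so the ynone and its acidic methylene appear only after all base is consumed.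

Step 3
Reactants: 7 4-ethoxy-1-(3,4,5-trimethoxyphenyl)but-3-yn-2-one; 8 3,4-dimethoxyfuran
Product: 10 1-(2-ethoxy-3-hydroxy-4,5-dimethoxyphenyl)-2-(3,4,5-trimethoxyphenyl)ethan-1-one, via oxanorbornadiene 9 (not isolated)
Conditions: 8 (2.5 equiv), PhMe, 60 °C, sealed; evaporate; CF3CO2H (cat.), CH2Cl2, 0 °C to rt
Reagents that add atoms: none
Why: Proposed new method: the electron-rich diene 8 and the acyl-activated alkyne of 7 should combine in a concerted but asynchronous (4+2) cycloaddition, with bonding leading at the ethoxy-bearing alkyne carbon, which forms C8–C8a and C4a–C5 and closes the six-membered carbocycle by intermolecular suprafacial annulation to give 9; the closest known reaction type is the Diels–Alder addition of 3,4-dimethoxyfuran to acetylenic esters followed by acid isomerization of the 7-oxanorbornadienes to 2,3-dimethoxyphenols. Protonation of the bridge oxygen and heterolysis of the C5–O bond should give a cation spread over C5, C7 and C8a, stabilized by the C7 methoxy and above all by the C8a ethoxy group, whereas breaking C8–O would put positive charge on the acyl-bearing C4a. Loss of the C8 proton then aromatizes ring A with the oxygen kept on C8. The two bridgehead stereocentres of 9 form as a racemate, locked relative to each other by the bicycle, and both are erased on aromatization, so no stereocontrol is needed. The symmetric furan leaves no regiochemical choice in the cycloaddition, and the one selectivity required, the direction of bridge opening, is secured by the push–pull polarization of the C8a(OEt)=C4a(acyl) double bond. The ethyl ynol ether has no sigmatropic pathway and should tolerate 60 °C, since retro-ene loss of ethylene from such ethers typically needs more than 100 °C.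

Step 4
Reactants: 10 1-(2-ethoxy-3-hydroxy-4,5-dimethoxyphenyl)-2-(3,4,5-trimethoxyphenyl)ethan-1-one
Product: 11 1-(2-ethoxy-3,4,5-trimethoxyphenyl)-2-(3,4,5-trimethoxyphenyl)ethan-1-one
Conditions: MeI, K2CO3, acetone, 40 °C
Reagents that add atoms: iodomethane, CI
Why: In this Williamson O-methylation K2CO3 deprotonates the phenol (the future C8 oxygen) but not appreciably the ketone methylene, so O-alkylation should prevail over C-alkylation.

Step 5
Reactants: 11 1-(2-ethoxy-3,4,5-trimethoxyphenyl)-2-(3,4,5-trimethoxyphenyl)ethan-1-one
Product: 13 1-(2-hydroxy-3,4,5-trimethoxyphenyl)-2-(3,4,5-trimethoxyphenyl)ethan-1-one, via dichloroboron phenoxide 12 (not isolated)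
Conditions: BCl3 (1.5 equiv), CH2Cl2, −78 to 0 °C; then H2O
Reagents that add atoms: none
Why: In this chelation-controlled ether cleavage BCl3 bridges the ketone oxygen and the ortho ethoxy oxygen and chloride displaces the ethyl group there, while the six methoxy groups, none of them ortho to the carbonyl, should survive at or below 0 °C.

Step 6
Reactants: 13 1-(2-hydroxy-3,4,5-trimethoxyphenyl)-2-(3,4,5-trimethoxyphenyl)ethan-1-one
Product: 15 6,7,8-trimethoxy-3-(3,4,5-trimethoxyphenyl)-4H-chromen-4-one, via enaminone 14 (not isolated)
Conditions: Me2NCH(OMe)2, PhMe, 90 °C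
Reagents that add atoms: N,N-dimethylformamide dimethyl acetal, COC(OC)N(C)C
Why: In this deoxybenzoin route to isoflavones the active methylene condenses with the formamide acetal to enaminone 14, the ortho phenol adds to the enamine carbon in a 6-endo conjugate addition and dimethylamine is eliminated, which closes the pyranone ring with C2 from the acetal carbon.

Compound list
1 | 3,4,5-trimethoxyphenylacetic acid | COc1cc(CC(=O)O)cc(OC)c1OC | starting material
2 | 1-[(3,4,5-trimethoxyphenyl)acetyl]-1H-imidazole (acyl imidazolide) | COc1cc(CC(=O)n2ccnc2)cc(OC)c1OC | intermediate (not isolated)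
3 | N-methoxy-N-methyl-2-(3,4,5-trimethoxyphenyl)acetamide | COc1cc(CC(=O)N(C)OC)cc(OC)c1OC | intermediate
4 | ethoxyacetylene (ethoxyethyne) | CCOC#C | starting material
5 | lithium ethoxyacetylide | CCOC#C[Li] | intermediate (not isolated)
6 | lithium 4-ethoxy-2-[methoxy(methyl)amino]-1-(3,4,5-trimethoxyphenyl)but-3-yn-2-olate (lithium hemiaminal adduct, racemic) | CCOC#CC([O-])(Cc1cc(OC)c(OC)c(OC)c1)N(C)OC.[Li+] | intermediate (not isolated)
7 | 4-ethoxy-1-(3,4,5-trimethoxyphenyl)but-3-yn-2-one | CCOC#CC(=O)Cc1cc(OC)c(OC)c(OC)c1 | intermediate
8 | 3,4-dimethoxyfuran | COc1cocc1OC | starting material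
9 | 1-(3-ethoxy-5,6-dimethoxy-7-oxabicyclo[2.2.1]hepta-2,5-dien-2-yl)-2-(3,4,5-trimethoxyphenyl)ethan-1-one (oxanorbornadiene, racemic, one enantiomer drawn) | CCOC1=C(C(=O)Cc2cc(OC)c(OC)c(OC)c2)[C@@H]3O[C@H]1C(OC)=C3OC | intermediate (not isolated)
10 | 1-(2-ethoxy-3-hydroxy-4,5-dimethoxyphenyl)-2-(3,4,5-trimethoxyphenyl)ethan-1-one | CCOc1c(O)c(OC)c(OC)cc1C(=O)Cc1cc(OC)c(OC)c(OC)c1 | intermediate
11 | 1-(2-ethoxy-3,4,5-trimethoxyphenyl)-2-(3,4,5-trimethoxyphenyl)ethan-1-one | CCOc1c(OC)c(OC)c(OC)cc1C(=O)Cc1cc(OC)c(OC)c(OC)c1 | intermediate
12 | 2-[(3,4,5-trimethoxyphenyl)acetyl]-4,5,6-trimethoxyphenyl dichloroborinate (dichloroboron phenoxide) | COc1cc(C(=O)Cc2cc(OC)c(OC)c(OC)c2)c(OB(Cl)Cl)c(OC)c1OC | intermediate (not isolated)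
13 | 1-(2-hydroxy-3,4,5-trimethoxyphenyl)-2-(3,4,5-trimethoxyphenyl)ethan-1-one | COc1cc(C(=O)Cc2cc(OC)c(OC)c(OC)c2)c(O)c(OC)c1OC | intermediate
14 | (E)-3-(dimethylamino)-1-(2-hydroxy-3,4,5-trimethoxyphenyl)-2-(3,4,5-trimethoxyphenyl)prop-2-en-1-one (enaminone; the geometry is immaterial, the push–pull alkene isomerizes readily) | CN(C)/C=C(/C(=O)c1cc(OC)c(OC)c(OC)c1O)c1cc(OC)c(OC)c(OC)c1 | intermediate (not isolated)
15 | 6,7,8-trimethoxy-3-(3,4,5-trimethoxyphenyl)-4H-chromen-4-one | COc1cc(-c2coc3c(OC)c(OC)c(OC)cc3c2=O)cc(OC)c1OC | target

Total step count: 6. Longest linear sequence: 6 steps (1 → 3 → 7 → 10 → 11 → 13 → 15).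

Steps most likely to fail

Step 3 (proposed new method). The donor-substituted ynone may be too weak a dienophile. The furan may instead add stepwise through its C2 to the ethoxy-bearing alkyne carbon and lose a proton, which gives alkenylation without ring closure. The bridge may also open in the unwanted direction. The fallback uses known chemistry, sets out from 1 and returns at 13. Acid 1 would be esterified with purchased 2,3,4-trimethoxyphenol (COc1ccc(O)c(OC)c1OC; DCC, DMAP, CH2Cl2) to give 2,3,4-trimethoxyphenyl (3,4,5-trimethoxyphenyl)acetate F1. A Fries rearrangement (BF3·OEt2, 80 °C, or TiCl4 in CH2Cl2) should then move the acyl group to the only free position ortho to the phenol oxygen, because the para position carries a methoxy group. This gives 13 directly and the route resumes at step 6.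

Step 2. The N,O-dimethylhydroxylamine set free at the quench may add to the ethoxy-bearing carbon of the ynone and displace ethoxide, the ynol ether may be hydrated during work-up, or the acetylide may enolize the amide and return it unchanged. The fallback sets out from 3 and returns at 7. Amide 3 would be reduced (LiAlH4, THF, −40 °C) to (3,4,5-trimethoxyphenyl)acetaldehyde F2. Lithium ethoxyacetylide 5 would be added at −78 °C to give racemic 4-ethoxy-1-(3,4,5-trimethoxyphenyl)but-3-yn-2-ol F3. The propargylic alcohol would be oxidized with MnO2 in CH2Cl2 to 7, so that the ynone never meets the hydroxylamine.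

Step 5. Chloride attack on the ethyl group is slower than on a methyl group, so regioselectivity may be lost: the neighbouring methoxy group (future C8–OMe) can be cleaved through the newly formed borate, or cleavage may remain incomplete. The fallback sets out from 10 and returns at 13. Phenol 10 would be treated with BCl3 (CH2Cl2, −78 to 0 °C) before the methylation, when no methoxy group sits next to the ethoxy group and both the ketone and the adjacent phenol borate deliver boron to the ethoxy oxygen. This should give 1-(2,3-dihydroxy-4,5-dimethoxyphenyl)-2-(3,4,5-trimethoxyphenyl)ethan-1-one F4. The hydroxyl that is not hydrogen-bonded to the ketone would then be methylated selectively with Me3SiCHN2 (MeOH/PhMe, 0 °C) to give 13.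

Further compounds
F1 | step 3 | 2,3,4-trimethoxyphenyl (3,4,5-trimethoxyphenyl)acetate | COc1cc(CC(=O)Oc2ccc(OC)c(OC)c2OC)cc(OC)c1OC
F2 | step 2 | (3,4,5-trimethoxyphenyl)acetaldehyde | COc1cc(CC=O)cc(OC)c1OC
F3 | step 2 | 4-ethoxy-1-(3,4,5-trimethoxyphenyl)but-3-yn-2-ol (racemic) | CCOC#CC(O)Cc1cc(OC)c(OC)c(OC)c1
F4 | step 5 | 1-(2,3-dihydroxy-4,5-dimethoxyphenyl)-2-(3,4,5-trimethoxyphenyl)ethan-1-one | COc1cc(C(=O)Cc2cc(OC)c(OC)c(OC)c2)c(O)c(O)c1OC
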